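**Strategy.** The cyclohexane ring is cut at C1–C2 and C4–C5 (quinic acid numbering). C5–C6–C1 is a masked 2,4-dioxobutanoate: keto ester at C1, chiral dioxane acetal at C5. C2–C3–C4 is an allyl 1,3-dianion equivalent, (E)-1,3-bis(trimethylsilyl)propene. One Lewis-acid operation joins them: acetal substitution forms C4–C5, then the new allylsilane adds to the C1 ketone, closing the ring and leaving a C3=C4 alkene. The step exploits the 1,3-related carbinol carbons C1 and C5 and the cis-3,4-diol, which is a cis-alkene in disguise. Osmylation, two successive vanilloylations and one hydrogenolysis finish the synthesis.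

Key step: step 4

Remark: ring atoms are numbered as in quinic acid (C1 bears OH and CO2H, C3 and C4 bear the two cis ester oxygens, C5 the free secondary OH), so the target is the 3,4-di-O-vanilloyl ester of (−)-quinic acid.

Step 1
Reactants: 1 ethyl vinyl ether; 2 oxalyl chloride
Product: 4 benzyl (E)-4-ethoxy-2-oxobut-3-enoate, via (E)-4-ethoxy-2-oxobut-3-enoyl chloride 3 (not isolated)
Conditions: (COCl)2 (1.5 equiv), neat, 0 °C to rt, excess (COCl)2 evaporated; then BnOH, Et3N, CH2Cl2, 0 °C
Reagents that add atoms: benzyl alcohol, OCc1ccccc1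
Why: Oxalyl chloride acylates the nucleophilic β-carbon of the enol ether and loss of HCl gives the E-configured vinylogous ester acid chloride (Tietze-type acylation of enol ethers), which benzyl alcohol esterifies by nucleophilic acyl substitution; no stereocentre is formed.

Step 2
Reactants: 4 benzyl (E)-4-ethoxy-2-oxobut-3-enoate; 5 anti-1,3-diphenylpropane-1,3-diol, its enantiomer chosen for the (5R) product of step 4
Product: 6 benzyl 3-(trans-4,6-diphenyl-1,3-dioxan-2-yl)-2-oxopropanoate
Conditions: PPTS (10 mol %), toluene, 5 Å molecular sieves, 60 °C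
Reagents that add atoms: none
Why: Acid-catalysed oxa-Michael addition of one hydroxyl to the β-alkoxy enone followed by transacetalisation with loss of ethanol should close the 1,3-dioxane (acetal formation under thermodynamic control); both stereocentres come unchanged from 5 and the C2 substituent sits equatorial.

Step 3
Reactants: 7 allyltrimethylsilane
Product: 8 (E)-1,3-bis(trimethylsilyl)propene
Conditions: sec-BuLi, TMEDA, THF, −78 °C; then Me3SiCl, −78 °C to rt
Reagents that add atoms: chlorotrimethylsilane, C[Si](C)(C)Cl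
Why: Deprotonation of the allylsilane gives a silyl-stabilised allyl anion that should be silylated at the less hindered γ-terminus to give the E-configured product (allyl anion silylation); no stereocentre is formed.

Step 4
Reactants: 6 benzyl 3-(trans-4,6-diphenyl-1,3-dioxan-2-yl)-2-oxopropanoate; 8 (E)-1,3-bis(trimethylsilyl)propene
Product: 11 benzyl (1S,5R)-1-hydroxy-5-(anti-3-hydroxy-1,3-diphenylpropoxy)cyclohex-3-ene-1-carboxylate, via open-chain allylsilane keto ester 9 (not isolated), via bis(trimethylsilyl) ether of the cyclohexene 10 (not isolated)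
Conditions: TMSOTf (20 mol %), CH2Cl2, −78 °C to −30 °C; then 1 M HCl, THF, 0 °C
Reagents that add atoms: none
Why: Proposed new method: TMSOTf silylates the dioxane oxygen next to the axial phenyl and opens the acetal to an oxocarbenium ion at C5, which the vinylsilane terminus of 8 attacks with loss of the allylic Me3Si group (Hosomi–Sakurai SE2′) to give allylsilane 9 with the C4–C5 bond; the regenerated silyl triflate then activates the α-keto ester and the terminal CH2 (C2) of this new allylsilane adds to C1 in an anti SE2′ sense, the C4 silyl group leaving so that the alkene is fixed at C3=C4 (10). The closest known reaction types are the Lewis-acid [3+3] annulation of bifunctional allylsilanes with 1,3-dielectrophiles, the Noyori and Johnson allylations of acetals and silicon-directed alkene placement in allylsilane-terminated cyclisations, but a 1,3-disilylpropene has not been paired with a keto acetal in one operation. The six-membered carbocycle closes 6-exo-trig at the ketone carbonyl with the allylsilane π bond endocyclic. C5 (R) is controlled by the chosen enantiomer of the C2-symmetric dioxane (SN2-like attack anti to the departing oxygen, Johnson model) and C1 (S) by a chair-like transition state with the ester equatorial and the C1 oxygen anti to the C5 ether, while the silyl-bearing C4 centre is transient and both epimers converge. The step needs the acetal to react before the ketone, which silyl triflate catalysis secures because it ionises acetals but does not activate ketones towards bimolecular allylation, and it needs ring closure to outrun β-silyl ether elimination, which the small Me3Si group and low temperature favour.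

Step 5
Reactants: 11 benzyl (1S,5R)-1-hydroxy-5-(anti-3-hydroxy-1,3-diphenylpropoxy)cyclohex-3-ene-1-carboxylate
Product: 12 benzyl (1S,5R)-5-[anti-3-(acetyloxy)-1,3-diphenylpropoxy]-1-hydroxycyclohex-3-ene-1-carboxylate
Conditions: Ac2O (1.2 equiv), pyridine, DMAP (2 mol %), CH2Cl2, 0 °C
Reagents that add atoms: acetic anhydride, CC(=O)OC(C)=O
Why: Pyridine/DMAP-mediated acetylation (nucleophilic acyl substitution) should cap only the secondary benzylic hydroxyl of the auxiliary chain, since the tertiary C1 hydroxyl flanked by the ester is too hindered at 0 °C, so that the later aroylations consume only the ring diol; no stereocentre is touched.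

Step 6
Reactants: 12 benzyl (1S,5R)-5-[anti-3-(acetyloxy)-1,3-diphenylpropoxy]-1-hydroxycyclohex-3-ene-1-carboxylate
Product: 13 benzyl (1S,3R,4R,5R)-5-[anti-3-(acetyloxy)-1,3-diphenylpropoxy]-1,3,4-trihydroxycyclohexane-1-carboxylate
Conditions: OsO4 (2 mol %), NMO, acetone/H2O 4:1, 0 °C to rt
Reagents that add atoms: N-methylmorpholine N-oxide, C[N+]1([O-])CCOCC1; water, O
Why: Upjohn dihydroxylation adds both oxygens syn and should take the alkene face opposite the allylic C5 ether (Kishi's empirical rule), which is also the side of the small axial C1 hydroxyl, so C3 (R) and C4 (R) arise cis to O1 and trans to O5.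

Step 7
Reactants: 14 4-(benzyloxy)-3-methoxybenzoic acid
Product: 15 4-(benzyloxy)-3-methoxybenzoyl chloride
Conditions: (COCl)2, DMF (cat.), CH2Cl2, 0 °C to rt
Reagents that add atoms: oxalyl chloride (compound 2), O=C(Cl)C(=O)Cl
Why: Vilsmeier-type activation by oxalyl chloride and catalytic DMF converts the acid into the acid chloride (nucleophilic acyl substitution); the benzyl ether is untouched.

Step 8
Reactants: 13 benzyl (1S,3R,4R,5R)-5-[anti-3-(acetyloxy)-1,3-diphenylpropoxy]-1,3,4-trihydroxycyclohexane-1-carboxylate; 15 4-(benzyloxy)-3-methoxybenzoyl chloride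
Product: 16 benzyl (1S,3R,4R,5R)-5-[anti-3-(acetyloxy)-1,3-diphenylpropoxy]-4-{[4-(benzyloxy)-3-methoxybenzoyl]oxy}-1,3-dihydroxycyclohexane-1-carboxylate
Conditions: Me2SnCl2 (5 mol %), i-Pr2NEt (1.5 equiv), 15 (1.05 equiv), THF, rt
Reagents that add atoms: none
Why: Dimethyltin dichloride reversibly chelates the cis-3,4-diol and should direct one equivalent of the acid chloride to the equatorial O4 in preference to the axial O3 and the tertiary O1 (tin-catalysed regioselective monoacylation of 1,2-diols), while any 3-O-monoester formed would converge in step 9; only an O–H bond reacts, so all configurations are retained.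

Step 9
Reactants: 16 benzyl (1S,3R,4R,5R)-5-[anti-3-(acetyloxy)-1,3-diphenylpropoxy]-4-{[4-(benzyloxy)-3-methoxybenzoyl]oxy}-1,3-dihydroxycyclohexane-1-carboxylate; 15 4-(benzyloxy)-3-methoxybenzoyl chloride
Product: 17 benzyl (1R,3R,4S,5R)-5-[anti-3-(acetyloxy)-1,3-diphenylpropoxy]-3,4-bis{[4-(benzyloxy)-3-methoxybenzoyl]oxy}-1-hydroxycyclohexane-1-carboxylate
Conditions: pyridine, DMAP (0.3 equiv), 15 (1.5 equiv), CH2Cl2, 0 °C to rt
Reagents that add atoms: none
Why: DMAP-catalysed acylation (nucleophilic acyl substitution) should esterify the remaining axial secondary C3 hydroxyl while the hindered tertiary C1 hydroxyl next to the ester stays free; only an O–H bond reacts, so all configurations are retained (the descriptors at C1 and C4 change by priority only).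

Step 10
Reactants: 17 benzyl (1R,3R,4S,5R)-5-[anti-3-(acetyloxy)-1,3-diphenylpropoxy]-3,4-bis{[4-(benzyloxy)-3-methoxybenzoyl]oxy}-1-hydroxycyclohexane-1-carboxylate
Product: 18 Burkinabin A, (1R,3R,4S,5R)-1,5-dihydroxy-3,4-bis[(4-hydroxy-3-methoxybenzoyl)oxy]cyclohexane-1-carboxylic acid
Conditions: H2 (3 atm), Pd(OH)2 on carbon, EtOAc/MeOH 1:1 with 1% AcOH, rt
Reagents that add atoms: none
Why: Catalytic hydrogenolysis should cleave every benzylic C–O bond in one operation (benzyl ester, two aryl benzyl ethers, the 1,3-diphenylpropyl ether at O5 and the benzylic acetate on that chain), whereas the two aryl esters on the ring, the aryl methyl ethers and all stereocentres are inert under these conditions.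

**Compound list**

1 | ethyl vinyl ether | C=COCC | starting material
2 | oxalyl chloride | O=C(Cl)C(=O)Cl | starting material
3 | (E)-4-ethoxy-2-oxobut-3-enoyl chloride | CCO/C=C/C(=O)C(=O)Cl | intermediate
4 | benzyl (E)-4-ethoxy-2-oxobut-3-enoate | CCO/C=C/C(=O)C(=O)OCc1ccccc1 | intermediate
5 | anti-1,3-diphenylpropane-1,3-diol (one enantiomer; auxiliary stereochemistry not shown here or in the compounds that carry it) | OC(c1ccccc1)CC(O)c1ccccc1 | starting material
6 | benzyl 3-(trans-4,6-diphenyl-1,3-dioxan-2-yl)-2-oxopropanoate | O=C(CC1OC(c2ccccc2)CC(c2ccccc2)O1)C(=O)OCc1ccccc1 | intermediate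
7 | allyltrimethylsilane | C=CC[Si](C)(C)C | starting material
8 | (E)-1,3-bis(trimethylsilyl)propene | C[Si](C)(C)C/C=C/[Si](C)(C)C | intermediate
9 | benzyl (4R)-4-[anti-1,3-diphenyl-3-(trimethylsilyloxy)propoxy]-2-oxo-5-(trimethylsilyl)hept-6-enoate (both C5 epimers) | C=CC([Si](C)(C)C)[C@H](OC(c1ccccc1)CC(O[Si](C)(C)C)c1ccccc1)CC(=O)C(=O)OCc1ccccc1 | intermediate
10 | benzyl (1S,5R)-5-[anti-1,3-diphenyl-3-(trimethylsilyloxy)propoxy]-1-(trimethylsilyloxy)cyclohex-3-ene-1-carboxylate | C[Si](C)(C)O[C@@]1(C(=O)OCc2ccccc2)CC=C[C@H](OC(c2ccccc2)CC(O[Si](C)(C)C)c2ccccc2)C1 | intermediate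
11 | benzyl (1S,5R)-1-hydroxy-5-(anti-3-hydroxy-1,3-diphenylpropoxy)cyclohex-3-ene-1-carboxylate | O[C@@]1(C(=O)OCc2ccccc2)CC=C[C@H](OC(c2ccccc2)CC(O)c2ccccc2)C1 | intermediate
12 | benzyl (1S,5R)-5-[anti-3-(acetyloxy)-1,3-diphenylpropoxy]-1-hydroxycyclohex-3-ene-1-carboxylate | O[C@@]1(C(=O)OCc2ccccc2)CC=C[C@H](OC(c2ccccc2)CC(OC(C)=O)c2ccccc2)C1 | intermediate
13 | benzyl (1S,3R,4R,5R)-5-[anti-3-(acetyloxy)-1,3-diphenylpropoxy]-1,3,4-trihydroxycyclohexane-1-carboxylate | O[C@H]1[C@H](OC(c2ccccc2)CC(OC(C)=O)c2ccccc2)C[C@](O)(C(=O)OCc2ccccc2)C[C@H]1O | intermediate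
14 | 4-(benzyloxy)-3-methoxybenzoic acid | COc1cc(C(=O)O)ccc1OCc1ccccc1 | starting material
15 | 4-(benzyloxy)-3-methoxybenzoyl chloride | COc1cc(C(=O)Cl)ccc1OCc1ccccc1 | intermediate
16 | benzyl (1S,3R,4R,5R)-5-[anti-3-(acetyloxy)-1,3-diphenylpropoxy]-4-{[4-(benzyloxy)-3-methoxybenzoyl]oxy}-1,3-dihydroxycyclohexane-1-carboxylate | COc1cc(C(=O)O[C@H]2[C@H](OC(c3ccccc3)CC(OC(C)=O)c3ccccc3)C[C@](O)(C(=O)OCc3ccccc3)C[C@H]2O)ccc1OCc1ccccc1 | intermediate
17 | benzyl (1R,3R,4S,5R)-5-[anti-3-(acetyloxy)-1,3-diphenylpropoxy]-3,4-bis{[4-(benzyloxy)-3-methoxybenzoyl]oxy}-1-hydroxycyclohexane-1-carboxylate | COc1cc(C(=O)O[C@H]2[C@H](OC(c3ccccc3)CC(OC(C)=O)c3ccccc3)C[C@](O)(C(=O)OCc3ccccc3)C[C@H]2OC(=O)c2ccc(OCc3ccccc3)c(OC)c2)ccc1OCc1ccccc1 | intermediate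
18 | Burkinabin A, (1R,3R,4S,5R)-1,5-dihydroxy-3,4-bis[(4-hydroxy-3-methoxybenzoyl)oxy]cyclohexane-1-carboxylic acid | COc1cc(C(=O)O[C@H]2[C@H](O)C[C@](O)(C(=O)O)C[C@H]2OC(=O)c2ccc(O)c(OC)c2)ccc1O | target

**Step count.** Total: 10 steps. Longest linear sequence: 8 steps (steps 1, 2, 4, 5, 6, 8, 9, 10).

**Steps most likely to fail**

1. Step 4 (Proposed new method). What may go wrong: bimolecular allylation of the keto ester before the acetal ionises (which would misplace the alkene), elimination across the β-silyl ether before ring closure, or erosion of facial selectivity in the acetal opening or at C1. The fallback uses known aldol chemistry; it sets out from 6 and comes back at 13. The C4–C5 bond would be made by a TMSOTf-catalysed Mukaiyama aldol opening of the dioxane (Noyori/Johnson type) with the (Z)-trimethylsilyl enol ether of 1-(tert-butyldimethylsilyloxy)propan-2-one, which should give the syn β-alkoxy ketone benzyl (4R,5S)-5-[(tert-butyldimethylsilyl)oxy]-4-(anti-3-hydroxy-1,3-diphenylpropoxy)-2,6-dioxoheptanoate F1, with the hand of the auxiliary in 6 chosen for this product. The C1–C2 bond would follow from an enamine-mediated intramolecular aldol addition of the methyl ketone to the α-keto ester (dehydroquinate-type cyclisation; pyrrolidine, AcOH, CH2Cl2, 0 °C), which under reversible conditions should favour the chair with the ester equatorial and give benzyl (1R,4S,5R)-4-[(tert-butyldimethylsilyl)oxy]-1-hydroxy-5-(anti-3-hydroxy-1,3-diphenylpropoxy)-3-oxocyclohexane-1-carboxylate F2. Acetylation of the auxiliary hydroxyl (Ac2O, pyridine, 0 °C) would give benzyl (1R,4S,5R)-5-[anti-3-(acetyloxy)-1,3-diphenylpropoxy]-4-[(tert-butyldimethylsilyl)oxy]-1-hydroxy-3-oxocyclohexane-1-carboxylate F3. LiBH(sec-Bu)3 at −78 °C should then deliver hydride from the equatorial side to give the axial C3 alcohol benzyl (1S,3R,4R,5R)-5-[anti-3-(acetyloxy)-1,3-diphenylpropoxy]-4-[(tert-butyldimethylsilyl)oxy]-1,3-dihydroxycyclohexane-1-carboxylate F4, and HF·pyridine would remove the silyl ether to give 13.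

2. Step 6. What may go wrong: poor facial selectivity, with osmylation on the face of the C5 ether instead of the face of the C1 hydroxyl. The fallback sets out from 12 and comes back at 13. It replaces steric control by hydrogen-bond-directed delivery: stoichiometric OsO4 with TMEDA in CH2Cl2 at −78 °C (Donohoe-type directed dihydroxylation), in which the homoallylic C1 hydroxyl guides the reagent to its own face, followed by cleavage of the osmate ester with aqueous NaHSO3. It makes no new compound (F0).

3. Step 10. What may go wrong: incomplete hydrogenolysis of the hindered secondary benzylic ether at O5, with acyl migration from O4 to O5 if the reaction has to be prolonged. The fallback sets out from 17 and comes back at 18. It replaces hydrogenolysis by Lewis-acid debenzylation: BCl3 with pentamethylbenzene as cation scavenger, CH2Cl2, −78 °C, which cleaves the benzyl ester, the aryl benzyl ethers and the benzylic ether and acetate of the auxiliary chain without hydrogen. It makes no new compound (F0).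

**Further compounds**

F1 | step 4 | benzyl (4R,5S)-5-[(tert-butyldimethylsilyl)oxy]-4-(anti-3-hydroxy-1,3-diphenylpropoxy)-2,6-dioxoheptanoate | CC(=O)[C@@H](O[Si](C)(C)C(C)(C)C)[C@H](OC(c1ccccc1)CC(O)c1ccccc1)CC(=O)C(=O)OCc1ccccc1
F2 | step 4 | benzyl (1R,4S,5R)-4-[(tert-butyldimethylsilyl)oxy]-1-hydroxy-5-(anti-3-hydroxy-1,3-diphenylpropoxy)-3-oxocyclohexane-1-carboxylate | CC(C)(C)[Si](C)(C)O[C@H]1[C@H](OC(c2ccccc2)CC(O)c2ccccc2)C[C@](O)(C(=O)OCc2ccccc2)CC1=O
F3 | step 4 | benzyl (1R,4S,5R)-5-[anti-3-(acetyloxy)-1,3-diphenylpropoxy]-4-[(tert-butyldimethylsilyl)oxy]-1-hydroxy-3-oxocyclohexane-1-carboxylate | CC(C)(C)[Si](C)(C)O[C@H]1[C@H](OC(c2ccccc2)CC(OC(C)=O)c2ccccc2)C[C@](O)(C(=O)OCc2ccccc2)CC1=O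
F4 | step 4 | benzyl (1S,3R,4R,5R)-5-[anti-3-(acetyloxy)-1,3-diphenylpropoxy]-4-[(tert-butyldimethylsilyl)oxy]-1,3-dihydroxycyclohexane-1-carboxylate | CC(C)(C)[Si](C)(C)O[C@H]1[C@H](OC(c2ccccc2)CC(OC(C)=O)c2ccccc2)C[C@](O)(C(=O)OCc2ccccc2)C[C@H]1O
F0 | step 6 | none | none
F0 | step 10 | none | none
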